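The earlier runs and the new flask are simulated for substances that don't exist; noise was put on by code.

In a one-step world, with starting material and partner giving target and nothing else, every starting material lost becomes target. The selectivity, target formed per starting material consumed, then stands at one in every flask, and the target fraction of the charge equals the conversion.

| flask | starting material | partner | second substrate | remark | time |
|---|---|---|---|---|---|
| violet | 0.027 M | 0.24 M | 0.20 M | run made earlier |  |
| teal | 0.78 M | 0.24 M | 0.20 M | run made earlier |  |
| noon | 0.020 M | 0.240 M | 0.200 M |  | 15 h |
| spring | 0.060 M | 0.240 M | 0.200 M |  | 15 h |
| dusk | 0.20 M | 0.240 M | 0.200 M |  | 15 h |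
| midnight | 0.60 M | 0.240 M | 0.200 M |  | 15 h |

- violet (time / h: target / %, starting material / %): 2.00: 21.4, 63.5; 4.00: 30.3, 44.9; 6.00: 37.3, 34.6; 8.00: 40.8, 26.8; 10.0: 45.4, 21.7; 12.0: 48.1, 18.3; 15.0: 48.8, 13.1
- teal (time / h: target / %, starting material / %): 2.00: 8.3, 17.7; 4.00: 10.4, 10.0; 6.00: 10.9, 5.2; 8.00: 12.0, 3.8; 10.0: 11.4, 3.6; 12.0: 12.6, 3.3; 15.0: 12.3, 2.6

(scatter of a reading: 1 percentage point)

- "hardly changes" means that all values lie within two and a half points (for a concentration: within two and a half percent of the largest)

- [target] at the end for noon, spring, dusk, midnight, in this order
- the course of these numbers from the first flask to the last (falls, then rises / falls all the way / rises all the way / hardly changes / rises, then falls)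

The last readings depart from that world: the violet run gives a selectivity of 0.562, the teal run 0.126. Both are readings and carry their scatter. Adding a second step that competes at a fixed share lowers the selectivity by the same factor in both runs, yet violet stands above teal, so a fixed share does not describe them. Adding a third loss, second order in starting material, makes the share lost grow with the charge, partner and second substrate being held at the same charges. The reckoning made here takes the reciprocal of the selectivity as a straight line in the charge, which is an approximation, since starting material falls during each run.

The two runs give that line without testing it. Its constant term and its charge-dependent term are equal at the crossing charge, the charge at which control passes from the fixed competition to the loss that grows with the charge: 0.191 M. The selectivity extrapolated to a vanishing charge is 0.641.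

The reckoning made here multiplies the selectivity from this line by the conversion of the nearest run. Noon, with violet's last reading of conversion, 86.9%, is reckoned at 0.504 of its charge as target, or 0.0101 M. Midnight, with teal's last reading of conversion, 97.4%, is reckoned at 0.151 of its charge, or 0.0906 M. On this line the fraction falls along the row, but the concentration rises: selectivity times charge climbs towards 0.122 M.

The forecast, made from the same two runs, gives 0.0098 M, 0.027 M, 0.059 M and 0.087 M, a course that rises all the way, on this ground: “The selectivity therefore tracks the charge”. Its two end values lie a little apart from those reckoned here.

The flask gives 0.0104 M, 0.0257 M, 0.0560 M and 0.0914 M, a course that rises all the way.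

    starting material + second substrate → cross product (k = 0.320 M⁻¹ h⁻¹)
    partner → decomposition product (k = 2.50 × 10⁻⁴ h⁻¹)
    2 starting material → self-condensation product (k = 1.10 M⁻¹ h⁻¹)
    second substrate + partner → second product (k = 0.670 M⁻¹ h⁻¹)
    starting material + partner → target (k = 0.600 M⁻¹ h⁻¹)

Midnight, charged at 3.13 crossing charges, shows a selectivity of 0.156 against 0.155 from the line. Dusk, charged at 1.04 crossing charges, shows 0.297 against 0.313. The largest single effect on midnight's target is the self-condensation of starting material: with that step taken away, target at the end reaches twice its value, 0.183 M against 0.0914 M.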